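**Strategy.** C3 (the carbinol) and C19 (the acetoxymethyl carbon) are both one-carbon oxygenated arms on quaternary C4, so C3, C4, C18 and C19 are carried as a methylmalonate on C5 of a preformed ring B. Ring A (C1–C5, C10) is then closed by forming C2–C3: a C2 α-sulfonyl carbanion acylates one of the two diastereotopic esters (Dieckmann-type). This one operation creates the trans-decalin and the C4 quaternary stereocentre. The attacked ester becomes the C3 ketone (later the equatorial alcohol), and the spectator ester becomes C19. The precursor is a monocyclic ring-B cyclohexane bearing the malonate on C5 and a 2-(phenylsulfonyl)ethyl chain on C10.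

Key step: step 9

Convention: labdane numbering of the target is used for all intermediates (C11 on C9, C17 = exocyclic CH2 on C8, C18 = CH3 and C19 = CH2O on C4, C20 = CH3 on C10); α is the face of ring B that carries C20, β the opposite face.
Assumption: 3-bromofuran-2(5H)-one (20) is taken as a purchasable building block.
Remark: C9 is carried from step 6 to step 12 with C11 on the β face (9-epi) and is set in step 13.

Step 1
Reactants: 1 2-methylcyclohex-2-en-1-one
Product: 2 (R)-2-methylcyclohex-2-en-1-ol
Conditions: (S)-2-methyl-CBS-oxazaborolidine (10 mol%), BH3·SMe2, THF, −20 °C; MeOH quench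
Reagents that add atoms: none
Why: Corey–Bakshi–Shibata reduction in which the trisubstituted alkenyl carbon should act as the large group, so that hydride adds to the Si face and gives the R carbinol (C9–O on the α face), whose configuration is relayed to C5 in step 3.

Step 2
Reactants: 2 (R)-2-methylcyclohex-2-en-1-ol; 3 2,2,5-trimethyl-1,3-dioxane-4,6-dione
Product: 4 (R)-2-methylcyclohex-2-enyl hydrogen methylmalonate
Conditions: toluene, 90 °C
Reagents that add atoms: none
Why: alcoholysis of a Meldrum's acid should open the dioxanedione to the malonic half ester with loss of acetone, the malonate CH being of no stereochemical consequence because it becomes planar in step 3.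

Step 3
Reactants: 4 (R)-2-methylcyclohex-2-enyl hydrogen methylmalonate
Product: 8 dimethyl 2-methyl-2-[(1S)-2-methylcyclohex-2-en-1-yl]propanedioate, via bis(trimethylsilyl) ketene acetal 5 (not isolated), via bis(trimethylsilyl) malonate 6 (not isolated), via malonic diacid 7 (not isolated)
Conditions: LiN(SiMe3)2 (2.2 equiv), Me3SiCl, THF, −78 → 65 °C; 1 M HCl; then MeI, K2CO3, DMF, rt
Reagents that add atoms: iodomethane CI
Why: Ireland–Claisen rearrangement, in which the suprafacial [3,3] shift should relay the C9–O configuration to the new C4–C5 bond (malonate on the α face of C5), move the alkene to C9=C10 and create no stereocentre at C4 because that carbon ends with two identical carboxyl groups, which O-methylation converts into the symmetric diester.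

Step 4
Reactants: 8 dimethyl 2-methyl-2-[(1S)-2-methylcyclohex-2-en-1-yl]propanedioate
Product: 9 dimethyl 2-methyl-2-[(1S)-2-methyl-4-oxocyclohex-2-en-1-yl]propanedioate
Conditions: Rh2(cap)4 (dirhodium tetracaprolactamate, 1 mol%), t-BuOOH (5 equiv), K2CO3, CH2Cl2, rt
Reagents that add atoms: tert-butyl hydroperoxide CC(C)(C)OO
Why: catalytic allylic C–H oxidation should take place at the unhindered ring CH2 next to the alkene CH (C8) and give the enone C8(=O)–C9=C10, the tertiary C5–H being shielded and deactivated by the malonate and untouched under these non-basic conditions.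

Step 5
Reactants: 9 dimethyl 2-methyl-2-[(1S)-2-methyl-4-oxocyclohex-2-en-1-yl]propanedioate
Product: 10 vinyl silyl enol ether (C10 quaternary)
Conditions: vinylmagnesium bromide, CuBr·SMe2 (20 mol%), Me3SiCl, HMPA, THF, −78 → −40 °C; Et3N quench
Reagents that add atoms: vinylmagnesium bromide C=C[Mg]Br; chlorotrimethylsilane C[Si](C)(C)Cl
Why: copper-catalysed, chlorosilane-accelerated 1,4-addition in which allylic strain with the C10 methyl should hold the C5 malonate pseudoaxial, so that the vinyl group (C1=C2) enters C10 on the opposite (β) face and the enolate is trapped regiospecifically as the C8–C9 silyl enol ether.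

Step 6
Reactants: 10 vinyl silyl enol ether (C10 quaternary)
Product: 11 vinyl keto acetal (9-epi)
Conditions: HC(OMe)3, Me3SiOTf (10 mol%), CH2Cl2, −78 °C; Et3N quench
Reagents that add atoms: trimethyl orthoformate COC(OC)OC
Why: Mukaiyama-type alkylation of the silyl enol ether by the dimethoxycarbenium ion should install C11 at the aldehyde oxidation level on C9 only, by axial attack anti to the C10 methyl (C11 on the β face), which is of no consequence because C9 is reset in step 13.

Step 7
Reactants: 11 vinyl keto acetal (9-epi)
Product: 12 sulfonylethyl keto acetal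
Conditions: PhSO2Cl, fac-Ir(ppy)3 (tris(2-phenylpyridinato)iridium, 1 mol%), (Me3Si)3SiH, MeCN, blue LEDs, rt
Reagents that add atoms: benzenesulfonyl chloride O=S(=O)(Cl)c1ccccc1
Why: photoredox radical hydrosulfonylation in which the sulfonyl radical should add to the terminal carbon (C2) of the only alkene and the C1 radical take hydrogen from the silane, giving the anti-Markovnikov sulfone without a new stereocentre.

Step 8
Reactants: 12 sulfonylethyl keto acetal
Product: 13 sulfonylethyl methylidene acetal
Conditions: Cp2TiMe2 (2 equiv), toluene, 65 °C, dark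
Reagents that add atoms: dimethyltitanocene C[Ti](C)(C1C=CC=C1)C1C=CC=C1
Why: Petasis methylenation, in which the non-basic titanocene methylidene should convert the hindered, enolisable C8 ketone into the exocyclic alkene without β-elimination of methoxide and faster than it attacks the neopentyl malonate esters.

Step 9
Reactants: 13 sulfonylethyl methylidene acetal
Product: 14 decalin β-keto sulfone (ring A closed)
Conditions: LiN(iPr)2 (2.3 equiv), THF, −78 → 0 °C; aq. NH4Cl
Reagents that add atoms: none
Why: Deprotonation α to the sulfone gives the C2 carbanion, which adds to one ester carbonyl (C3) and expels methoxide, and the second equivalent of base turns the β-keto sulfone into its enolate, which makes the closure irreversible. The closest known reaction type is the intramolecular Claisen (Dieckmann-type) acylation of an α-sulfonyl carbanion by an ester. Ring A closes in the 6-exo-trig mode through a chair fused trans to ring B, both tethers being equatorial on C5 and C10. The new C4 stereocentre is set by which diastereotopic ester is attacked: the spectator group that must sit axial and syn to the C10 methyl should be the flat CO2Me (smaller syn-axial penalty than CH3), so that C18 ends equatorial (β) and the future C19 axial (α), while the C2 stereocentre is transient and erased in step 10. The step needs selective C2 deprotonation, which the substrate secures because C4 is quaternary (no enolisable ester), C8 is already an alkene (no ketone enolate) and the acetal is inert to base.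

Step 10
Reactants: 14 decalin β-keto sulfone (ring A closed)
Product: 15 decalin keto ester
Conditions: SmI2 (2.2 equiv), THF/MeOH, −78 °C
Reagents that add atoms: none
Why: reductive desulfonylation of a β-keto sulfone by single-electron transfer should cleave the C2–S bond much faster than the ketone, the ester or the isolated alkene is reduced, returning C2 to CH2.

Step 11
Reactants: 15 decalin keto ester
Product: 16 diol acetal
Conditions: LiAlH4, THF, −78 → 0 °C
Reagents that add atoms: none
Why: hydride reduction in which the C3 ketone should be reduced first by axial attack from the open β face (giving the equatorial 3α-alcohol) and the C19 ester then reduced to the primary alcohol on warming.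

Step 12
Reactants: 16 diol acetal
Product: 17 9-epi aldehyde diol
Conditions: aq. oxalic acid, THF, rt
Reagents that add atoms: water O
Why: mild acetal hydrolysis should unveil the C11 aldehyde while the weak acid leaves the exocyclic alkene in place.

Step 13
Reactants: 17 9-epi aldehyde diol
Product: 18 aldehyde diol with natural C9
Conditions: LiN(SiMe3)2 (3.3 equiv), THF, −78 °C; then AcOH, −78 °C
Reagents that add atoms: none
Why: kinetic protonation of the dienolate (O–C11=C9–C8=C17) at its α-carbon C9 should occur axially from the β face, anti to the C10 methyl, returning the β,γ-unsaturated aldehyde with H9 β and C11 equatorial (α) whichever C9 epimer enters.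

Step 14
Reactants: 18 aldehyde diol with natural C9
Product: 19 (E)-alkenyl pinacol boronate
Conditions: Cl2CHBpin, CrCl2 (8 equiv), LiI, THF, rt
Reagents that add atoms: 2-(dichloromethyl)-4,4,5,5-tetramethyl-1,3,2-dioxaborolane ClC(Cl)B1OC(C)(C)C(C)(C)O1
Why: Takai–Utimoto boryl olefination, in which the geminal dichromium reagent should add to the aldehyde and eliminate to the (E)-alkenylboronate under non-basic conditions that leave C9 and the free diol untouched.

Step 15
Reactants: 19 (E)-alkenyl pinacol boronate; 20 3-bromofuran-2(5H)-one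
Product: 21 14-deoxy-11,12-didehydroandrographolide
Conditions: Pd(PPh3)4 (5 mol%), CsF, THF, 50 °C
Reagents that add atoms: none
Why: Suzuki–Miyaura coupling of the alkenylboronate with the α-bromobutenolide should form the C12–C13 bond with retention of the E geometry, fluoride activation avoiding aqueous base.

Step 16
Reactants: 21 14-deoxy-11,12-didehydroandrographolide
Product: 22 19-O-acetyl-14-deoxy-11,12-didehydroandrographolide (target)
Conditions: AcCl (1.05 equiv), 2,4,6-collidine, CH2Cl2, −78 °C
Reagents that add atoms: acetyl chloride CC(Cl)=O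
Why: chemoselective acylation, in which the primary C19 hydroxyl should react much faster than the secondary C3 hydroxyl flanked by quaternary C4.

**Compound list**

1 | 2-methylcyclohex-2-en-1-one | CC1=CCCCC1=O | starting material
2 | (R)-2-methylcyclohex-2-en-1-ol | O[C@@H]1CCCC=C1C | intermediate
3 | 2,2,5-trimethyl-1,3-dioxane-4,6-dione (methyl Meldrum's acid) | CC1C(=O)OC(C)(C)OC1=O | starting material
4 | 2-methyl-3-{[(1R)-2-methylcyclohex-2-en-1-yl]oxy}-3-oxopropanoic acid (both epimers at the malonate CH) | CC(C(=O)O)C(=O)O[C@@H]1CCCC=C1C | intermediate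
5 | trimethylsilyl 2-methyl-3-{[(1R)-2-methylcyclohex-2-en-1-yl]oxy}-3-(trimethylsilyloxy)prop-2-enoate (bis-silyl ketene acetal) | CC(C(=O)O[Si](C)(C)C)=C(O[Si](C)(C)C)O[C@@H]1CCCC=C1C | intermediate
6 | bis(trimethylsilyl) 2-methyl-2-[(1S)-2-methylcyclohex-2-en-1-yl]propanedioate | C[Si](C)(C)OC(=O)C(C)(C(=O)O[Si](C)(C)C)[C@H]1CCCC=C1C | intermediate
7 | 2-methyl-2-[(1S)-2-methylcyclohex-2-en-1-yl]propanedioic acid | OC(=O)C(C)(C(=O)O)[C@H]1CCCC=C1C | intermediate
8 | dimethyl 2-methyl-2-[(1S)-2-methylcyclohex-2-en-1-yl]propanedioate | COC(=O)C(C)(C(=O)OC)[C@H]1CCCC=C1C | intermediate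
9 | dimethyl 2-methyl-2-[(1S)-2-methyl-4-oxocyclohex-2-en-1-yl]propanedioate | COC(=O)C(C)(C(=O)OC)[C@H]1CCC(=O)C=C1C | intermediate
10 | dimethyl 2-[(1S,2R)-2-ethenyl-2-methyl-4-(trimethylsilyloxy)cyclohex-3-en-1-yl]-2-methylpropanedioate (vinyl β, trans to the malonate; C20 α) | COC(=O)C(C)(C(=O)OC)[C@H]1CCC(O[Si](C)(C)C)=C[C@]1(C)C=C | intermediate
11 | dimethyl 2-[(1S,2R,3S)-3-(dimethoxymethyl)-2-ethenyl-2-methyl-4-oxocyclohexyl]-2-methylpropanedioate (CH(OMe)2 on C9 β, 9-epi) | COC(=O)C(C)(C(=O)OC)[C@H]1CCC(=O)[C@H](C(OC)OC)[C@]1(C)C=C | intermediate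
12 | dimethyl 2-[(1S,2R,3S)-3-(dimethoxymethyl)-2-methyl-4-oxo-2-[2-(phenylsulfonyl)ethyl]cyclohexyl]-2-methylpropanedioate | COC(=O)C(C)(C(=O)OC)[C@H]1CCC(=O)[C@H](C(OC)OC)[C@]1(C)CCS(=O)(=O)c1ccccc1 | intermediate
13 | dimethyl 2-[(1S,2R,3S)-3-(dimethoxymethyl)-2-methyl-4-methylidene-2-[2-(phenylsulfonyl)ethyl]cyclohexyl]-2-methylpropanedioate | COC(=O)C(C)(C(=O)OC)[C@H]1CCC(=C)[C@H](C(OC)OC)[C@]1(C)CCS(=O)(=O)c1ccccc1 | intermediate
14 | trans-decalin β-keto sulfone: C2–SO2Ph (both epimers), C3 ketone, C4 with CO2Me α (axial, cis to C20) and CH3 β, 5β-H, 10α-CH3, C8=CH2, C9 with CH(OMe)2 β | C=C1CC[C@@H]2[C@](C)(C(=O)OC)C(=O)C(S(=O)(=O)c3ccccc3)C[C@@]2(C)[C@H]1C(OC)OC | intermediate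
15 | trans-decalin keto ester: as 14 with C2 = CH2 | C=C1CC[C@@H]2[C@](C)(C(=O)OC)C(=O)CC[C@@]2(C)[C@H]1C(OC)OC | intermediate
16 | diol acetal: 3α-OH (equatorial), C19 CH2OH α (axial), C18 β, 5β-H, 10α-CH3, C8=CH2, C9 with CH(OMe)2 β | C=C1CC[C@@H]2[C@](C)(CO)[C@H](O)CC[C@@]2(C)[C@H]1C(OC)OC | intermediate
17 | (1S,4aS,5R,6R,8aR)-6-hydroxy-5-(hydroxymethyl)-5,8a-dimethyl-2-methylidenedecahydronaphthalene-1-carbaldehyde (CHO β, 9-epi) | C=C1CC[C@@H]2[C@](C)(CO)[C@H](O)CC[C@@]2(C)[C@H]1C=O | intermediate
18 | (1R,4aS,5R,6R,8aR)-6-hydroxy-5-(hydroxymethyl)-5,8a-dimethyl-2-methylidenedecahydronaphthalene-1-carbaldehyde (CHO α, equatorial, natural C9) | C=C1CC[C@@H]2[C@](C)(CO)[C@H](O)CC[C@@]2(C)[C@@H]1C=O | intermediate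
19 | (E)-alkenyl pinacol boronate of 18 (C9–CH=CH–Bpin, 3α-OH and 19-OH free) | C=C1CC[C@@H]2[C@](C)(CO)[C@H](O)CC[C@@]2(C)[C@@H]1/C=C/B1OC(C)(C)C(C)(C)O1 | intermediate
20 | 3-bromofuran-2(5H)-one | O=C1OCC=C1Br | starting material
21 | 3-[(E)-2-[(1R,4aS,5R,6R,8aR)-6-hydroxy-5-(hydroxymethyl)-5,8a-dimethyl-2-methylidenedecahydronaphthalen-1-yl]ethenyl]furan-2(5H)-one (14-deoxy-11,12-didehydroandrographolide) | C=C1CC[C@@H]2[C@](C)(CO)[C@H](O)CC[C@@]2(C)[C@@H]1/C=C/C1=CCOC1=O | intermediate
22 | 3-[(E)-2-[(1R,4aS,5R,6R,8aR)-5-(acetoxymethyl)-6-hydroxy-5,8a-dimethyl-2-methylidenedecahydronaphthalen-1-yl]ethenyl]furan-2(5H)-one | C=C1CC[C@@H]2[C@](C)(COC(C)=O)[C@H](O)CC[C@@]2(C)[C@@H]1/C=C/C1=CCOC1=O | target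

**Count.** Total: 16 steps. Longest linear sequence: 16 steps (1 → 22); 3 and 20 enter as purchased building blocks.

**Steps most likely to fail**

Step 9 (key step). The acylation is irreversible, so discrimination between the two diastereotopic esters may be low, or attack on the neopentyl ester may be slow. The fallback sets out from 13 and comes back at 16, and makes the ring closure reversible so that the choice is thermodynamic. Reduction of both esters with LiAlH4 would give the sulfonyl diol F3, and Swern oxidation the non-enolisable sulfonyl dialdehyde F4. KN(SiMe3)2 in THF (−78 → 0 °C) would then close ring A by a reversible sulfone–aldehyde aldol addition, forming the same C2–C3 bond and giving the hydroxy sulfone aldehyde F5 with the small formyl group axial. NaBH4 would reduce the remaining formyl group to the sulfonyl diol F6, and Na(Hg)/Na2HPO4 in MeOH would remove the sulfonyl group to give 16.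

Step 5. The 1,4-addition may be too slow at the congested β-carbon C10, so that 1,2-addition or reduction of the enone takes over. The fallback sets out from 9 and comes back at 11, and uses a Lewis-acid-driven allyl transfer followed by one-carbon trimming. Hosomi–Sakurai allylation (allyltrimethylsilane, TiCl4, CH2Cl2, −78 °C) with trapping of the titanium enolate by HC(OMe)3 would give the allyl keto acetal F1. RuHCl(CO)(PPh3)3 in toluene would move the alkene inward to the (E)-propenyl keto acetal F2. Ethenolysis (second-generation Hoveyda–Grubbs catalyst, ethylene, CH2Cl2) would cut it back to the vinyl compound 11.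

Step 13. Enolisation of the hindered aldehyde with a lithium amide may be incomplete or accompanied by self-condensation, and protonation at C17 would conjugate the alkene into C8–C9. The fallback sets out from 17 and comes back at 18, and separates enolisation from protonation. Soft enolisation with Me3SiOTf/Et3N in CH2Cl2 would give the tris(trimethylsilyl) dienol ether F7 (both hydroxyls silylated as well). Protodesilylation with Bu4NF buffered by AcOH in THF at −78 °C would then deliver the proton to C9 from the β face, free both hydroxyls and give 18.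

Further compounds
F1 | step 5 | dimethyl 2-[(1S,2R,3S)-3-(dimethoxymethyl)-2-methyl-4-oxo-2-(prop-2-en-1-yl)cyclohexyl]-2-methylpropanedioate | COC(=O)C(C)(C(=O)OC)[C@H]1CCC(=O)[C@H](C(OC)OC)[C@]1(C)CC=C
F2 | step 5 | dimethyl 2-[(1S,2R,3S)-3-(dimethoxymethyl)-2-methyl-4-oxo-2-[(E)-prop-1-en-1-yl]cyclohexyl]-2-methylpropanedioate | COC(=O)C(C)(C(=O)OC)[C@H]1CCC(=O)[C@H](C(OC)OC)[C@]1(C)/C=C/C
F3 | step 9 | sulfonyl diol: 13 with both CO2Me groups reduced to CH2OH | OCC(C)(CO)[C@H]1CCC(=C)[C@H](C(OC)OC)[C@]1(C)CCS(=O)(=O)c1ccccc1
F4 | step 9 | sulfonyl dialdehyde: 13 with both CO2Me groups replaced by CHO | O=CC(C)(C=O)[C@H]1CCC(=C)[C@H](C(OC)OC)[C@]1(C)CCS(=O)(=O)c1ccccc1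
F5 | step 9 | trans-decalin hydroxy sulfone aldehyde: 3α-OH, C2–SO2Ph, C4 with CHO α (axial) and CH3 β, C9 with CH(OMe)2 β | C=C1CC[C@@H]2[C@](C)(C=O)[C@H](O)C(S(=O)(=O)c3ccccc3)C[C@@]2(C)[C@H]1C(OC)OC
F6 | step 9 | trans-decalin sulfonyl diol: F5 with the formyl group reduced to CH2OH | C=C1CC[C@@H]2[C@](C)(CO)[C@H](O)C(S(=O)(=O)c3ccccc3)C[C@@]2(C)[C@H]1C(OC)OC
F7 | step 13 | tris(trimethylsilyl) dienol ether of 17 (C9=C11–OSiMe3, 3-OSiMe3, 19-OSiMe3) | C=C1CC[C@@H]2[C@](C)(CO[Si](C)(C)C)[C@H](O[Si](C)(C)C)CC[C@@]2(C)C1=CO[Si](C)(C)C
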